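The constants of this flask are unknown, but one ratio of them can be read, roughly and on a supposition, from its first seconds, the epsilon run.

| flask | starting material | reagent in the second phase | remark | time | volume of the second phase over the first |
|---|---|---|---|---|---|
| epsilon | 2.4 M | 1 equiv | the very flask that is asked about, followed so far |  |  |
| flask | 2.4 M | 1.00 equiv |  | 2.0 min | 1.0 |

epsilon run (percent of the starting material charged)

| time / s | target / % | starting material / % |
|---|---|---|
| 10.0 | 1.4 | 99.0 |
| 20.0 | 4.3 | 95.5 |
| 40.0 | 11.2 | 88.2 |

(readings scatter by 0.5 percentage points)

- in the second phase: reagent in the second phase; everything else is in the first
- charges count per volume of the first phase; a concentration in a rate is the amount of a species over the volume of its own phase; every rate counts per litre of the first phase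
- the earlier runs hold the two phases in the same ratio of volumes as the flask asked about

- how much target there is at 2.0 min, in percent of the starting material charged
- the change that raises the amount of target at 2.0 min, in percent of the starting material charged most ("none" if none brings more than 2 percentage points) (amber / green / none)
- amount of target at 2.0 min, in percent of the starting material charged, after amber

1. The bench rule says that all starting material lost is target. At 40.0 s you have lost 11.8% and hold 11.2% of target, so you keep 0.949 of the loss. That gap of 0.6 percentage points stands against a scatter of 0.5 points, so what follows is rough.

2. Suppose the gap is target lost to the same reagent that makes it. Take the rate at which target goes, per unit of target, and divide it by the rate at which starting material goes, per unit of starting material. Reagent and time drop out. What remains is the selectivity factor s. Early on, the kept share is 1 − s × loss/2, so s reads 0.862.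

3. Here is the border of the bench rule. Target's loss over its making equals s × target/starting material, which is 0.109 at 40.0 s. On this supposition, target stops rising where that ratio reaches one.

4. If a is the fraction of starting material left, target is (a − a^s)/(s − 1). My straight line through the last two readings leaves 59.0% at 2.0 min. The bench rule then says 41.0%, and the curve says 32.3%. The curve has no clock, so it gives me no figure for amber or green.

5. The forecast, reckoned its own way, gives 32%, picks amber and puts that change at 57%: “Doubling the reagent doubles the rate in either case”.

6. The flask gives 30.3%. The choice is amber, which adds 11 points, while green adds 1.5 points. Amber reaches 41.2%.

    reagent in the reaction phase ⇌ reagent in the second phase, rate k1*([reagent in the reaction phase] - [reagent in the second phase]/K1) per volume of the first phase (partition coefficient = 0.320, kL = 0.0130 s⁻¹)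
    reagent in the reaction phase + target → over-reacted product (k = 0.00210 M⁻¹ s⁻¹)
    reagent in the reaction phase + target → over-reaction product (k = 3.60 × 10⁻⁴ M⁻¹ s⁻¹)
    starting material + reagent in the reaction phase → target (k = 0.00330 M⁻¹ s⁻¹)

Put this flask's 64% of starting material left at 2.00 min into the curve, and s gives 29.5% of target, against 30.3% found. Now take the neighbour, the same flask read at 8.0 min, with 35% of starting material left. The bench rule says 65.0%. The loss-to-making ratio there, with s as read, is 1.04, about one. The curve says 39.5%, and that neighbour holds 42.1% of target.

All runs are simulated on assumed constants, and the scatter is random.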